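**Plan**

1. Numbering used here: cyclopentane C1(H)–C2–C3(OH)–C4(Me2)–C5(OH); cycloheptanone C5–C6–C7–C8(Me)–C9(Me, chain)–C10(=O)–C1; C11–C12 link; C13–C16 butenolide. β is the face of the C3 oxygen (H-1 and both ring methyls are β; the C5 hydroxyl and the side chain are α).
2. Retrosynthesis: cut C12–C13 (B-alkyl Suzuki), then C9–C11 and C9–CH3 (two enolate alkylations), then open the seven-membered ring at C6–C7 and C9–C10 in one operation. This gives a 2-(silylmethyl)allyl cation (C7–C8–C9, its CH2Si carbon becoming the C8 methyl) and a cyclopentane carrying the diene C6=C5–C1=C10–OSi.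
3. Enabling feature: the four-carbon arc C6–C5–C1–C10 of the cycloheptanone sits on the two adjacent cyclopentane carbons C5 and C1. It can therefore be presented as an s-cis-locked 1,2-bis(alkylidene)cyclopentane whose C10 oxygen is a silyl enol ether, and the C8 methyl branch is the trace of a trimethylenemethane-type three-carbon partner.
4. Forward order: cyclopentane (from 2,2-dimethylcyclopentane-1,3-dione), then the seven-membered ring by cationic (4+3) annulation, then C8, C5/C1 and C9 on the bicycle, butenolide last.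
5. Stereochemistry: C3 from a CBS desymmetrisation. The C10 carbinol from a second, reagent-controlled CBS reduction relays to C8 (hydroxyl-directed hydrogenation), C5 (hydroxyl-directed epoxidation) and C1 (stereospecific semipinacol hydride shift, trans fusion). C9 is set by enolate attack anti to the C8 methyl.

Key step: step 6

Remark on the chemistry: the sense of induction of both CBS reductions is assigned from the usual large/small model and would have to be confirmed on the first intermediate.

**Route**

Step 1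
Reactants: 1 2,2-dimethylcyclopentane-1,3-dione
Product: 2 (R)-3-hydroxy-2,2-dimethylcyclopentan-1-one
Conditions: (S)-2-methyl-CBS-oxazaborolidine (10 mol %), catecholborane (1.0 equiv), toluene, −78 to −40 °C
Reagents that add atoms: none
Why: CBS desymmetrising mono-reduction of the prochiral 1,3-dione: with the quaternary carbon as the large group the (S)-catalyst should give the (R)-carbinol that becomes C3, and the hydroxy ketone should be reduced further only slowly at this temperature.

Step 2
Reactants: 2 (R)-3-hydroxy-2,2-dimethylcyclopentan-1-one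
Product: 3 (R)-3-[(tert-butyldimethylsilyl)oxy]-2,2-dimethylcyclopentan-1-one
Conditions: TBSCl, imidazole, DMF, rt
Reagents that add atoms: tert-butyldimethylsilyl chloride, CC(C)(C)[Si](C)(C)Cl
Why: Routine silylation masks the C3 hydroxyl as a bulky, non-directing ether that later shields the β face.

Step 3
Reactants: 3 (R)-3-[(tert-butyldimethylsilyl)oxy]-2,2-dimethylcyclopentan-1-one
Product: 4 (R,E)-3-[(tert-butyldimethylsilyl)oxy]-5-[(dimethylamino)methylidene]-2,2-dimethylcyclopentan-1-one
Conditions: t-BuOCH(NMe2)2, toluene, 90 °C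
Reagents that add atoms: tert-butoxybis(dimethylamino)methane (Bredereck's reagent), CN(C)C(OC(C)(C)C)N(C)C
Why: Aminomethylenation with Bredereck's reagent can occur only at the single enolisable α-CH2 (the other α-carbon is quaternary) and installs C10 at the formyl oxidation level as a vinylogous amide.

Step 4
Reactants: 4 (R,E)-3-[(tert-butyldimethylsilyl)oxy]-5-[(dimethylamino)methylidene]-2,2-dimethylcyclopentan-1-one
Product: 5 (R)-4-[(tert-butyldimethylsilyl)oxy]-2,3,3-trimethylcyclopent-1-ene-1-carbaldehyde
Conditions: MeLi, CeCl3, THF, −78 °C; then AcOH/NaOAc, THF/H2O, rt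
Reagents that add atoms: methyllithium, [Li]C; water, O
Why: CeCl3-assisted 1,2-addition of MeLi to the vinylogous amide carbonyl, then acid-induced loss of water and hydrolysis of the vinylogous iminium ion (Stork–Danheiser-type 1,3-carbonyl transposition), should give the β-methyl enal, the new methyl being C6.

Step 5
Reactants: 5 (R)-4-[(tert-butyldimethylsilyl)oxy]-2,3,3-trimethylcyclopent-1-ene-1-carbaldehyde
Product: 6 (R)-tert-butyl({2,2-dimethyl-3-methylidene-4-[(triethylsilyloxy)methylidene]cyclopentyl}oxy)dimethylsilane (E/Z mixture at the enol ether)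
Conditions: TESOTf, Et3N, Et2O, −78 to 0 °C
Reagents that add atoms: triethylsilyl triflate, CC[Si](CC)(CC)OS(=O)(=O)C(F)(F)F
Why: Soft enolisation (O-silylation of the enal, then removal of one of the only γ-hydrogens, those of the C6 methyl) should give the s-cis-locked 1-silyloxy diene; the enol ether geometry is irrelevant because C10 is oxidised later.

Step 6
Reactants: 6 (R)-tert-butyl({2,2-dimethyl-3-methylidene-4-[(triethylsilyloxy)methylidene]cyclopentyl}oxy)dimethylsilane; 7 2-[(trimethylsilyl)methyl]prop-2-en-1-ol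
Product: 10 (3R)-3-(tert-butyldimethylsilyloxy)-4,4-dimethyl-8-methylidene-Δ1(5)-hydroazulen-10-ol (skeleton numbering; both C10 epimers), via allyl triflate 8 (not isolated), via cycloadduct triethylsilyl ether 9 (not isolated)
Conditions: 7, Tf2O, 2,6-di-tert-butyl-4-methylpyridine, CH2Cl2, −78 °C; add 6, −78 to −50 °C; then Et3N·3HF, THF, 0 °C
Reagents that add atoms: none
Why: The triflate 8 behaves as a 2-(silylmethyl)allyl cation: the γ-carbon C6 of the silyl dienol ether attacks its CH2 terminus in a vinylogous Mukaiyama alkylation (C6–C7), and the resulting unsaturated silyloxocarbenium ion is captured at C10 by the tethered allylsilane in a Hosomi–Sakurai closure (C9–C10), loss of Me3Si+ leaving the C8 exocyclic methylene. The closest known reaction type is the (4+3) cycloaddition of 2-(trimethylsilylmethyl)allyl cations with 1,3-dienes, here run stepwise through the oxocarbenium ion. The seven-membered ring closes in the second bond formation, 7-exo-trig with respect to the oxocarbenium carbon (endo with respect to the allylsilane π bond), while the cyclopentane is carried through unchanged. The only new stereocentre, C10, is not controlled and is erased in step 7, so no facial selectivity is required. The step does need γ- over α-attack and (4+3) over (3+2) closure; both alternatives would build a quaternary carbon (at C1, or at C5 next to the gem-dimethyl carbon C4). The symmetrical three-carbon partner removes any regiochemical question, and the two exocyclic double bonds on adjacent ring carbons hold the diene s-cis.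

Step 7
Reactants: 10 (3R)-3-(tert-butyldimethylsilyloxy)-4,4-dimethyl-8-methylidene-Δ1(5)-hydroazulen-10-ol (C10 epimers)
Product: 11 (3R)-3-(tert-butyldimethylsilyloxy)-4,4-dimethyl-8-methylidene-Δ1(5)-hydroazulen-10-one
Conditions: Dess–Martin periodinane, NaHCO3, CH2Cl2, 0 °C
Reagents that add atoms: none
Why: Dess–Martin oxidation converges the epimeric allylic alcohols on one enone and erases the uncontrolled C10 centre; buffered, non-basic conditions should keep the β,γ-exocyclic alkene out of conjugation.

Step 8
Reactants: 11 (3R)-3-(tert-butyldimethylsilyloxy)-4,4-dimethyl-8-methylidene-Δ1(5)-hydroazulen-10-one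
Product: 12 (3R,10S)-3-(tert-butyldimethylsilyloxy)-4,4-dimethyl-8-methylidene-Δ1(5)-hydroazulen-10-ol (10α-OH)
Conditions: (R)-2-methyl-CBS-oxazaborolidine (20 mol %), catecholborane, toluene, −78 °C
Reagents that add atoms: none
Why: CBS reduction (1,2-selective on the transoid enone) under reagent control, with the fully substituted alkenyl arm as the large group, should give the (10S)-alcohol, that is the hydroxyl on the α face, independent of the remote C3 centre.

Step 9
Reactants: 12 (3R,10S)-3-(tert-butyldimethylsilyloxy)-4,4-dimethyl-8-methylidene-Δ1(5)-hydroazulen-10-ol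
Product: 13 (3R,8R,10S)-3-(tert-butyldimethylsilyloxy)-4,4,8-trimethyl-Δ1(5)-hydroazulen-10-ol (8β-methyl, 10α-OH)
Conditions: [Rh(nbd)(dppb)]BF4 (5 mol %), H2 (50 atm), CH2Cl2, rt
Reagents that add atoms: none
Why: Hydroxyl-directed hydrogenation with a cationic rhodium catalyst: the homoallylic C10 hydroxyl binds the metal and hydrogen is delivered to the 1,1-disubstituted alkene from the α face, so the C8 methyl ends up β; the tetrasubstituted C1=C5 alkene is inert to this catalyst and high pressure suppresses isomerisation of the exocyclic alkene.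

Step 10
Reactants: 13 (3R,8R,10S)-3-(tert-butyldimethylsilyloxy)-4,4,8-trimethyl-Δ1(5)-hydroazulen-10-ol
Product: 14 (1S,3R,5S,8R,10S)-1α,5α-epoxy-3-(tert-butyldimethylsilyloxy)-4,4,8-trimethylhydroazulen-10-ol (epoxide syn to the 10α-OH)
Conditions: VO(acac)2 (5 mol %), t-BuOOH, CH2Cl2, 0 °C to rt
Reagents that add atoms: tert-butyl hydroperoxide, CC(C)(C)OO
Why: Vanadium-catalysed hydroxyl-directed epoxidation delivers oxygen to the tetrasubstituted allylic alkene syn to the C10 hydroxyl, that is on the α face, which is also the face away from the C3 silyl ether (matched), and so fixes the C5 oxygen.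

Step 11
Reactants: 14 (1S,3R,5S,8R,10S)-1α,5α-epoxy-3-(tert-butyldimethylsilyloxy)-4,4,8-trimethylhydroazulen-10-ol
Product: 16 (1R,3R,5R,8R)-3-(tert-butyldimethylsilyloxy)-5-(triethylsilyloxy)-4,4,8-trimethylhydroazulen-10-one (trans-fused: 1β-H and 5α-OTES), via epoxy silyl ether 15 (not isolated)
Conditions: TESOTf (2.2 equiv), i-Pr2NEt, 4 Å MS, CH2Cl2, −78 to −40 °C
Reagents that add atoms: triethylsilyl triflate, CC[Si](CC)(CC)OS(=O)(=O)C(F)(F)F
Why: Semipinacol rearrangement of a 2,3-epoxy silyl ether (the non-aldol aldol process): after in-flask silylation the silyl triflate opens the epoxide at C1 with antiperiplanar 1,2-hydride shift from C10 (H-10 is β, anti to the α C1–O bond), which gives the C10 ketone, places hydrogen on the β face of C1 with inversion and leaves the α oxygen on C5 as its silyl ether, so the trans ring fusion should be set stereospecifically.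

Step 12
Reactants: 16 (1R,3R,5R,8R)-3-(tert-butyldimethylsilyloxy)-5-(triethylsilyloxy)-4,4,8-trimethylhydroazulen-10-one
Product: 17 (1R,3R,5R,8R)-3-(tert-butyldimethylsilyloxy)-5-(triethylsilyloxy)-4,4,8,9-tetramethylhydroazulen-10-one (C9 epimers)
Conditions: LiN(i-Pr)2, THF, −78 °C; MeI, −78 to −40 °C
Reagents that add atoms: iodomethane, CI
Why: Kinetic enolate alkylation: the amide base removes a proton from the unhindered C9 methylene rather than from the ring-fusion methine C1, and methylation gives the 9-methyl ketone as an epimer mixture that converges in the next step.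

Step 13
Reactants: 17 (1R,3R,5R,8R)-3-(tert-butyldimethylsilyloxy)-5-(triethylsilyloxy)-4,4,8,9-tetramethylhydroazulen-10-one; 18 phenyl vinyl sulfoxide
Product: 20 (1R,3R,5R,8R,9S)-9-ethenyl-3-(tert-butyldimethylsilyloxy)-5-(triethylsilyloxy)-4,4,8,9-tetramethylhydroazulen-10-one (9β-methyl and 9α-vinyl), via sulfoxide adduct 19 (not isolated)
Conditions: LiN(i-Pr)2, THF, −78 to −20 °C; 18, −78 °C to rt; aq. NH4Cl; then toluene, NaHCO3, 110 °C
Reagents that add atoms: none
Why: Deprotonation at C9 (C1–H is shielded by the adjacent quaternary, silyloxy-bearing C5) gives the tetrasubstituted enolate, which should add to the vinyl sulfoxide (Michael addition of a vinyl cation equivalent) on the face anti to the neighbouring C8 methyl, the usual outcome for 2,3-dimethylcycloalkanone enolates, so that the C9 methyl is β and the new chain α; thermal sulfoxide syn-elimination then reveals the vinyl group.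

Step 14
Reactants: 20 (1R,3R,5R,8R,9S)-9-ethenyl-3-(tert-butyldimethylsilyloxy)-5-(triethylsilyloxy)-4,4,8,9-tetramethylhydroazulen-10-one; 21 4-bromofuran-2(5H)-one
Product: 23 3-O-tert-butyldimethylsilyl-5-O-triethylsilyl ether of the target, via alkylborane 22 (not isolated)
Conditions: 9-BBN, THF, rt; then 21, PdCl2(dppf) (5 mol %), AsPh3, K3PO4, DMF/H2O, rt to 40 °C
Reagents that add atoms: none
Why: Anti-Markovnikov hydroboration of the neopentyl vinyl group with 9-BBN (much faster than reduction of the hindered ketone) and B-alkyl Suzuki–Miyaura coupling with the vinylogous acyl bromide should forge C12–C13 and complete the β-substituted butenolide without touching a stereocentre.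

Step 15
Reactants: 23 3-O-tert-butyldimethylsilyl-5-O-triethylsilyl ether of the target
Product: 24 target, (1R,3R,5R,8R,9S)-3,5-dihydroxy-4,4,8,9-tetramethyl-9-[2-(5-oxo-2,5-dihydrofuran-3-yl)ethyl]hydroazulen-10-one (skeleton numbering)
Conditions: HF (48 % aq.), MeCN, 0 °C to rt
Reagents that add atoms: none
Why: Acidic fluoride desilylation removes the tertiary triethylsilyl and the secondary tert-butyldimethylsilyl ethers; under these non-basic conditions neither epimerisation at C1 nor retro-aldol cleavage of the β-hydroxy ketone is expected.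

**Compound list**

1 | 2,2-dimethylcyclopentane-1,3-dione | CC1(C)C(=O)CCC1=O | starting material
2 | (R)-3-hydroxy-2,2-dimethylcyclopentan-1-one | CC1(C)C(=O)CC[C@H]1O | intermediate
3 | (R)-3-[(tert-butyldimethylsilyl)oxy]-2,2-dimethylcyclopentan-1-one | CC1(C)C(=O)CC[C@H]1O[Si](C)(C)C(C)(C)C | intermediate
4 | (R,E)-3-[(tert-butyldimethylsilyl)oxy]-5-[(dimethylamino)methylidene]-2,2-dimethylcyclopentan-1-one | CC1(C)C(=O)/C(=C/N(C)C)C[C@H]1O[Si](C)(C)C(C)(C)C | intermediate
5 | (R)-4-[(tert-butyldimethylsilyl)oxy]-2,3,3-trimethylcyclopent-1-ene-1-carbaldehyde | CC1(C)C(C)=C(C=O)C[C@H]1O[Si](C)(C)C(C)(C)C | intermediate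
6 | (R)-tert-butyl({2,2-dimethyl-3-methylidene-4-[(triethylsilyloxy)methylidene]cyclopentyl}oxy)dimethylsilane, enol ether E/Z mixture | CC1(C)C(=C)C(=CO[Si](CC)(CC)CC)C[C@H]1O[Si](C)(C)C(C)(C)C | intermediate
7 | 2-[(trimethylsilyl)methyl]prop-2-en-1-ol | C=C(CO)C[Si](C)(C)C | starting material
8 | 2-[(trimethylsilyl)methyl]prop-2-en-1-yl trifluoromethanesulfonate (not isolated) | C=C(COS(=O)(=O)C(F)(F)F)C[Si](C)(C)C | intermediate
9 | C10 triethylsilyl ether of 10, C10 epimers (not isolated) | C=C1CCC2=C(C[C@@H](O[Si](C)(C)C(C)(C)C)C2(C)C)C(O[Si](CC)(CC)CC)C1 | intermediate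
10 | (3R)-3-(tert-butyldimethylsilyloxy)-4,4-dimethyl-8-methylidene-Δ1(5)-hydroazulen-10-ol, C10 epimers | C=C1CCC2=C(C[C@@H](O[Si](C)(C)C(C)(C)C)C2(C)C)C(O)C1 | intermediate
11 | (3R)-3-(tert-butyldimethylsilyloxy)-4,4-dimethyl-8-methylidene-Δ1(5)-hydroazulen-10-one | C=C1CCC2=C(C[C@@H](O[Si](C)(C)C(C)(C)C)C2(C)C)C(=O)C1 | intermediate
12 | (3R,10S)-3-(tert-butyldimethylsilyloxy)-4,4-dimethyl-8-methylidene-Δ1(5)-hydroazulen-10-ol | C=C1CCC2=C(C[C@@H](O[Si](C)(C)C(C)(C)C)C2(C)C)[C@@H](O)C1 | intermediate
13 | (3R,8R,10S)-3-(tert-butyldimethylsilyloxy)-4,4,8-trimethyl-Δ1(5)-hydroazulen-10-ol | C[C@@H]1CCC2=C(C[C@@H](O[Si](C)(C)C(C)(C)C)C2(C)C)[C@@H](O)C1 | intermediate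
14 | (1S,3R,5S,8R,10S)-1α,5α-epoxy-3-(tert-butyldimethylsilyloxy)-4,4,8-trimethylhydroazulen-10-ol | C[C@@H]1CC[C@]23O[C@@]3(C[C@@H](O[Si](C)(C)C(C)(C)C)C2(C)C)[C@@H](O)C1 | intermediate
15 | C10 triethylsilyl ether of 14 (not isolated) | C[C@@H]1CC[C@]23O[C@@]3(C[C@@H](O[Si](C)(C)C(C)(C)C)C2(C)C)[C@@H](O[Si](CC)(CC)CC)C1 | intermediate
16 | (1R,3R,5R,8R)-3-(tert-butyldimethylsilyloxy)-5-(triethylsilyloxy)-4,4,8-trimethylhydroazulen-10-one | C[C@@H]1CC[C@@]2(O[Si](CC)(CC)CC)[C@@H](C[C@@H](O[Si](C)(C)C(C)(C)C)C2(C)C)C(=O)C1 | intermediate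
17 | (1R,3R,5R,8R)-3-(tert-butyldimethylsilyloxy)-5-(triethylsilyloxy)-4,4,8,9-tetramethylhydroazulen-10-one, C9 epimers | C[C@@H]1CC[C@@]2(O[Si](CC)(CC)CC)[C@@H](C[C@@H](O[Si](C)(C)C(C)(C)C)C2(C)C)C(=O)C1C | intermediate
18 | phenyl vinyl sulfoxide | C=CS(=O)c1ccccc1 | starting material
19 | 9-[2-(phenylsulfinyl)ethyl] adduct of 17, sulfoxide epimers (not isolated) | C[C@@H]1CC[C@@]2(O[Si](CC)(CC)CC)[C@@H](C[C@@H](O[Si](C)(C)C(C)(C)C)C2(C)C)C(=O)[C@@]1(C)CCS(=O)c1ccccc1 | intermediate
20 | (1R,3R,5R,8R,9S)-9-ethenyl-3-(tert-butyldimethylsilyloxy)-5-(triethylsilyloxy)-4,4,8,9-tetramethylhydroazulen-10-one | C[C@@H]1CC[C@@]2(O[Si](CC)(CC)CC)[C@@H](C[C@@H](O[Si](C)(C)C(C)(C)C)C2(C)C)C(=O)[C@@]1(C)C=C | intermediate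
21 | 4-bromofuran-2(5H)-one | BrC1=CC(=O)OC1 | starting material
22 | B-alkyl-9-BBN from 20, boron on C12 (not isolated) | C[C@@H]1CC[C@@]2(O[Si](CC)(CC)CC)[C@@H](C[C@@H](O[Si](C)(C)C(C)(C)C)C2(C)C)C(=O)[C@@]1(C)CCB1C2CCCC1CCC2 | intermediate
23 | 3-O-tert-butyldimethylsilyl-5-O-triethylsilyl ether of the target | C[C@@H]1CC[C@@]2(O[Si](CC)(CC)CC)[C@@H](C[C@@H](O[Si](C)(C)C(C)(C)C)C2(C)C)C(=O)[C@@]1(C)CCC1=CC(=O)OC1 | intermediate
24 | target, (1R,3R,5R,8R,9S) in skeleton numbering | C[C@@H]1CC[C@@]2(O)[C@@H](C[C@@H](O)C2(C)C)C(=O)[C@@]1(C)CCC1=CC(=O)OC1 | target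

**Step count**

Total steps: 15. Longest linear sequence: 15 steps (1 to 24); compounds 7, 18 and 21 are used as purchased.

**Steps most likely to fail**

1. Step 6. The silyl group may be lost from the oxocarbenium ion before the allylsilane closes the ring, so that the cascade stops after the first bond. The allyl triflate may also self-condense, or the silyl triflate released may ionise the allylic silyl ether once formed. Fallback, from 4 back to 10, with the two bonds made separately by known reactions: commercial 3-methylbut-3-en-1-ol is dilithiated (n-BuLi, TMEDA) and C-silylated to 3-[(trimethylsilyl)methyl]but-3-en-1-ol F1, which is converted (I2, PPh3, imidazole) into 4-iodo-2-[(trimethylsilyl)methyl]but-1-ene F2. The organolithium from F2 (t-BuLi, −78 °C), with CeCl3, is added to enaminone 4 in place of MeLi, and the same acidic work-up should give the enal carrying the allylsilane chain on C5, F3, in which C6–C7 is already in place. Fluoride-triggered (TBAF) intramolecular 1,2-allylation of the aldehyde then closes the seven-membered ring at C9–C10 and gives 10.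

2. Step 11. The epoxide may open at the C5–O bond instead, with Wagner–Meerwein migration of a C4 methyl, or the C9–C10 ring bond may migrate in place of hydride (ring contraction). Fallback, from 14 back to 16: Dess–Martin oxidation gives the α,β-epoxy ketone F4. SmI2 (THF/MeOH, −78 °C) then cleaves the C1–O bond reductively; protonation of the samarium enolate from the β face, away from the metal-bound C5 alkoxide, should give the trans β-hydroxy ketone F5. If the cis isomer forms, the enolisable ring-fusion centre is equilibrated. Silylation of the tertiary hydroxyl (TESOTf, 2,6-lutidine) gives 16.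

3. Step 13. The hindered tetrasubstituted enolate may add slowly or reversibly to the vinyl sulfoxide, or enolisation toward C1 may compete and lead to β-elimination of the silanol. Fallback, from 17 back to 20: the enolate is alkylated with allyl bromide, the most dependable electrophile for a quaternary carbon of this kind (again anti to the C8 methyl), to give the 9-allyl ketone F6. RuHCl(CO)(PPh3)3 moves the double bond to the 9-(E)-prop-1-enyl ketone F7, and ethenolysis with the second-generation Hoveyda–Grubbs catalyst under ethylene trims it to the vinyl ketone 20.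

**Further compounds**

F1 | step 6 | 3-[(trimethylsilyl)methyl]but-3-en-1-ol | C=C(CCO)C[Si](C)(C)C
F2 | step 6 | 4-iodo-2-[(trimethylsilyl)methyl]but-1-ene | C=C(CCI)C[Si](C)(C)C
F3 | step 6 | (R)-4-[(tert-butyldimethylsilyl)oxy]-3,3-dimethyl-2-{3-[(trimethylsilyl)methyl]but-3-en-1-yl}cyclopent-1-ene-1-carbaldehyde | CC1(C)C(CCC(=C)C[Si](C)(C)C)=C(C=O)C[C@H]1O[Si](C)(C)C(C)(C)C
F4 | step 11 | (1R,3R,5S,8R)-1α,5α-epoxy-3-(tert-butyldimethylsilyloxy)-4,4,8-trimethylhydroazulen-10-one | C[C@@H]1CC[C@]23O[C@@]3(C[C@@H](O[Si](C)(C)C(C)(C)C)C2(C)C)C(=O)C1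
F5 | step 11 | (1R,3R,5R,8R)-3-(tert-butyldimethylsilyloxy)-5-hydroxy-4,4,8-trimethylhydroazulen-10-one | C[C@@H]1CC[C@@]2(O)[C@@H](C[C@@H](O[Si](C)(C)C(C)(C)C)C2(C)C)C(=O)C1
F6 | step 13 | (1R,3R,5R,8R,9S)-9-allyl-3-(tert-butyldimethylsilyloxy)-5-(triethylsilyloxy)-4,4,8,9-tetramethylhydroazulen-10-one | C[C@@H]1CC[C@@]2(O[Si](CC)(CC)CC)[C@@H](C[C@@H](O[Si](C)(C)C(C)(C)C)C2(C)C)C(=O)[C@@]1(C)CC=C
F7 | step 13 | (1R,3R,5R,8R,9R)-9-[(E)-prop-1-enyl]-3-(tert-butyldimethylsilyloxy)-5-(triethylsilyloxy)-4,4,8,9-tetramethylhydroazulen-10-one | C[C@@H]1CC[C@@]2(O[Si](CC)(CC)CC)[C@@H](C[C@@H](O[Si](C)(C)C(C)(C)C)C2(C)C)C(=O)[C@@]1(C)/C=C/C
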